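The synthesis rests on cutting the C8–C9 bond of the ten-membered carbocycle (germacrane numbering). The feature exploited is the pair of adjacent, trans-disposed ester-bearing ring carbons C8 and C9. They are flanked by C7 of the lactone ring and by the fully substituted C10 of the furanone ring, and retrosynthetically each is an aldehyde. Low-valent titanium reunites them, closing the carbocycle onto the finished 3(2H)-furanone ring and setting C8 and C9 in one operation. The precursor is an open-chain dialdehyde. It is a furanone with a non-enolisable formyl group (C9) on C10 and, beyond the Z C4=C5 alkene, a chain ending in the C8 formyl group. The methylene lactone is masked as its C6/C12 bis-TBS ether.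

Key step: step 19

Remarks on the chemistry:
- Germacrane numbering is used for every intermediate.
- CIP letters change with the substituents, although no centre and no alkene is ever inverted. C6 always stays cis to C3 (or to iodine) across C4=C5. This alkene is Z in the vinyl iodides and the furanones. It is E in the enyne, ynone and enaminone stages, because CH2O outranks an alkynyl or aminoalkenyl carbon.
- The C1 carbinol made in the lactate aldol is an inconsequential epimer mixture until step 16 oxidises it.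
- C6 and C7 are set by an auxiliary because C10 is too remote to steer that bond formation. The syn aldol array is the one that maps onto the trans-fused lactone.
- Assumption: the ring-trans (threo) 8,9-diol is taken as the main product of step 19.

Step 1
Reactants: 1 2-methylenepropane-1,3-diol
Product: 2 2-{[(tert-butyldimethylsilyl)oxy]methyl}prop-2-en-1-ol
Conditions: NaH (1.0 equiv), THF, 0 °C; TBSCl (1.0 equiv), 0 °C to rt
Reagents that add atoms: tert-butyldimethylsilyl chloride, CC(C)(C)[Si](C)(C)Cl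
Why: O-silylation of the sparingly soluble monosodium alkoxide caps only one of the two equivalent hydroxyls (the future O12).

Step 2
Reactants: 2 2-{[(tert-butyldimethylsilyl)oxy]methyl}prop-2-en-1-ol
Product: 4 tert-butyl{[2-(chloromethyl)allyl]oxy}dimethylsilane, via allylic mesylate 3 (not isolated)
Conditions: MsCl, Et3N, THF, 0 °C; then LiCl, DMF, rt
Reagents that add atoms: lithium chloride, [Li+].[Cl-]
Why: Mesylation followed by chloride displacement is a standard allylic chlorination, and direct and allylic (SN2 and SN2') attack give the same product here, so no regiochemical issue exists.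

Step 3
Reactants: 4 tert-butyl{[2-(chloromethyl)allyl]oxy}dimethylsilane
Product: 6 3-{[(tert-butyldimethylsilyl)oxy]methyl}but-3-enoic acid, via allylmagnesium chloride 5 (not isolated)
Conditions: Mg turnings (excess), THF, 0 °C, slow addition of 4; CO2 (dry gas), −40 °C to rt; 10% aq citric acid
Reagents that add atoms: carbon dioxide, O=C=O
Why: Grignard carboxylation, in which both termini of the 2-substituted allyl unit are CH2 groups so that alpha and gamma attack on CO2 give the same beta,gamma-unsaturated acid (the CO2 carbon becomes C8), slow addition of the chloride holding back Wurtz coupling.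

Step 4
Reactants: 6 3-{[(tert-butyldimethylsilyl)oxy]methyl}but-3-enoic acid; 7 (S)-4-benzyloxazolidin-2-one
Product: 10 (S)-4-benzyl-3-(3-{[(tert-butyldimethylsilyl)oxy]methyl}but-3-enoyl)oxazolidin-2-one, via mixed pivalic anhydride 8 (not isolated), via lithium oxazolidinide 9 (not isolated)
Conditions: 6, PivCl, Et3N, THF, −20 °C; 7, n-BuLi, THF, −78 °C (second flask); combine, −78 to 0 °C; aq NH4Cl
Reagents that add atoms: none
Why: N-acylation of the lithiated Evans auxiliary by a mixed anhydride occurs at the less hindered carbonyl, and the cold, short contact keeps the 1,1-disubstituted alkene out of conjugation.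

Step 5
Reactants: 11 but-2-yne-1,4-diol
Product: 12 4-[(tert-butyldiphenylsilyl)oxy]but-2-yn-1-ol
Conditions: 11 (3 equiv), TBDPSCl (1 equiv), imidazole, DMF, 0 °C to rt
Reagents that add atoms: tert-butyldiphenylsilyl chloride, CC(C)(C)[Si](Cl)(c1ccccc1)c1ccccc1
Why: Statistical monosilylation, in which the excess of the cheap water-soluble diol suppresses the bis-ether and is washed out, leaving the free hydroxyl (future O6) that directs step 6 and the protected one as O15.

Step 6
Reactants: 12 4-[(tert-butyldiphenylsilyl)oxy]but-2-yn-1-ol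
Product: 14 (Z)-4-[(tert-butyldiphenylsilyl)oxy]-3-iodobut-2-en-1-ol, via sodium alkenylalanate 13 (not isolated)
Conditions: NaAlH2(OCH2CH2OMe)2 (Red-Al), THF, 0 °C to rt; EtOAc; I2, −78 to 0 °C; aq Rochelle salt, Na2S2O3
Reagents that add atoms: iodine, II
Why: Hydroxyl-directed trans-hydroalumination of a propargylic alcohol puts hydride on C5 and aluminium on C4 in the five-membered alanate 13, and iodinolysis with retention fixes iodine cis to C6, which is the ring-cis C4=C5 geometry of the target.

Step 7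
Reactants: 14 (Z)-4-[(tert-butyldiphenylsilyl)oxy]-3-iodobut-2-en-1-ol
Product: 15 (Z)-4-[(tert-butyldiphenylsilyl)oxy]-3-iodobut-2-enal
Conditions: activated MnO2, CH2Cl2, rt, dark; used at once
Reagents that add atoms: none
Why: Heterogeneous allylic oxidation with MnO2 is neutral and stops at the enal, so the Z iodoalkene and the silyl ether are preserved.

Step 8
Reactants: 10 (S)-4-benzyl-3-(3-{[(tert-butyldimethylsilyl)oxy]methyl}but-3-enoyl)oxazolidin-2-one; 15 (Z)-4-[(tert-butyldiphenylsilyl)oxy]-3-iodobut-2-enal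
Product: 17 Evans syn aldol adduct (4Z,6S,7S), via boron dienolate 16 (not isolated)
Conditions: 10, Bu2BOTf, Et3N, CH2Cl2, −78 to 0 °C; 15, −78 to −10 °C; pH 7 buffer, MeOH, 30% H2O2, 0 °C
Reagents that add atoms: none
Why: Evans syn aldol, in which the Z boron dienolate 16 reacts at its alpha carbon (C7) through a Zimmerman–Traxler chair on the face away from the benzyl group, setting C6 and C7 together in the syn relation (the trans-lactone series) and in the required absolute sense by reagent control.

Step 9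
Reactants: 17 Evans syn aldol adduct (4Z,6S,7S)
Product: 18 C6 TBS ether of the aldol adduct (4Z,6S,7S)
Conditions: TBSOTf, 2,6-lutidine, CH2Cl2, −78 to 0 °C
Reagents that add atoms: tert-butyldimethylsilyl triflate, CC(C)(C)[Si](C)(C)OS(=O)(=O)C(F)(F)F
Why: Silyl triflate with a hindered pyridine base silylates the hindered allylic carbinol without retro-aldol, and a blocked O6 cannot later cyclise onto the cis alkyne.

Step 10
Reactants: 18 C6 TBS ether of the aldol adduct (4Z,6S,7S)
Product: 19 (2R,3S,4Z)-3-(TBS-oxy)-6-(TBDPS-oxy)-5-iodo-2-[3-(TBS-oxy)prop-1-en-2-yl]hex-4-en-1-ol (C8 alcohol; 6S,7R)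
Conditions: LiBH4, MeOH (1 equiv), Et2O, 0 °C
Reagents that add atoms: none
Why: Reductive removal of the Evans auxiliary, borohydride attacking the exocyclic imide carbonyl (C8) to give the primary alcohol without touching C7, the vinyl iodide or the silyl ethers, with 7 recovered.

Step 11
Reactants: 20 (S)-lactic acid; 21 pivalaldehyde
Product: 22 (2S,5S)-2-tert-butyl-5-methyl-1,3-dioxolan-4-one
Conditions: p-TsOH (cat.), H2SO4 (cat.), pentane, reflux, Dean–Stark; crystallisation from pentane, −78 °C
Reagents that add atoms: none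
Why: Acid-catalysed acetalisation with azeotropic water removal (first stage of self-regeneration of stereocentres) sets the acetal centre cis to the methyl group under thermodynamic control, and the cis isomer is purified by crystallisation.

Step 12
Reactants: 22 (2S,5S)-2-tert-butyl-5-methyl-1,3-dioxolan-4-one; 23 3-(trimethylsilyl)prop-2-ynal
Product: 25 (2S,5R)-2-tert-butyl-5-[1-hydroxy-3-(trimethylsilyl)prop-2-yn-1-yl]-5-methyl-1,3-dioxolan-4-one (carbinol epimers), via lithium enolate 24 (not isolated)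
Conditions: LDA, THF, −78 °C; 23, −78 °C; AcOH quench
Reagents that add atoms: none
Why: Aldol addition of the planar enolate 24, one face of which is shielded by the tert-butyl group, so that the aldehyde carbon (C1) enters where hydrogen stood (overall retention) and creates quaternary C10 in the configuration of the target, lithium enolates adding 1,2 to ynals at low temperature.

Step 13
Reactants: 25 (2S,5R)-2-tert-butyl-5-[1-hydroxy-3-(trimethylsilyl)prop-2-yn-1-yl]-5-methyl-1,3-dioxolan-4-one
Product: 27 (2S)-2-methylpent-4-yne-1,2,3-triol (C3 epimers), via silylated triol 26 (not isolated)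
Conditions: LiBH4, THF, 0 °C to rt; then MeOH, K2CO3 (0.3 equiv), rt; acidic resin, evaporation with MeOH
Reagents that add atoms: none
Why: Borohydride reduction of the lactone-type carbonyl (C9) collapses the acetal (the released pivalaldehyde is reduced too) without touching the alkyne, and base-catalysed methanolysis then cleaves the alkynyl C–Si bond (protodesilylation).

Step 14
Reactants: 27 (2S)-2-methylpent-4-yne-1,2,3-triol
Product: 28 (2S)-2-methyl-1-[(triethylsilyl)oxy]pent-4-yne-2,3-diol (C3 epimers)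
Conditions: TESCl (1.05 equiv), imidazole, CH2Cl2–DMF, −40 °C
Reagents that add atoms: triethylsilyl chloride, CC[Si](Cl)(CC)CC
Why: Chemoselective silylation, the primary hydroxyl reacting much faster at low temperature than the secondary propargylic and tertiary ones, and O9 must be blocked because it would otherwise close a six-membered pyranone in step 17.

Step 15
Reactants: 19 C8 alcohol vinyl iodide (6S,7R); 28 (2S)-2-methyl-1-[(triethylsilyl)oxy]pent-4-yne-2,3-diol
Product: 29 seco enyne triol (4E,6R,7R,10S; C1 epimers)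
Conditions: PdCl2(PPh3)2 (5 mol %), CuI (10 mol %), Et3N, THF, rt, degassed
Reagents that add atoms: none
Why: Sonogashira coupling forms C3–C4 with retention of the alkene geometry and tolerates the free hydroxyls.

Step 16
Reactants: 29 seco enyne triol (4E,6R,7R,10S; C1 epimers)
Product: 30 alpha'-hydroxy enynone (4E,6R,7R,10S)
Conditions: activated MnO2, CH2Cl2, rt
Reagents that add atoms: none
Why: MnO2 oxidises only the activated propargylic C1 carbinol, leaves the unactivated primary C8 hydroxyl and the tertiary C10 hydroxyl alone and removes the undefined centre.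

Step 17
Reactants: 30 alpha'-hydroxy enynone (4E,6R,7R,10S)
Product: 33 furanone 8,9-diol (4Z,6R,7R,10S), via enaminone 31 (not isolated), via TES furanone 32 (not isolated)
Conditions: Et2NH, EtOH, 0 °C to rt; evaporate; AcOH–THF–H2O (3:1:1), rt
Reagents that add atoms: none
Why: Amine-mediated 5-endo cyclisation of an alpha'-hydroxy ynone, in which diethylamine adds to C3 (conjugate addition), aqueous acetic acid lets the C10 hydroxyl displace the amine by addition–elimination to give the 3(2H)-furanone, and the same medium then hydrolyses the primary TES ether much faster than the TBS and TBDPS ethers.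

Step 18
Reactants: 33 furanone 8,9-diol (4Z,6R,7R,10S)
Product: 34 seco dialdehyde (4Z,6R,7S,10S)
Conditions: Dess–Martin periodinane (3 equiv), NaHCO3, CH2Cl2, 0 °C to rt; pentane–Et2O, filtration through a short pad; used at once
Reagents that add atoms: none
Why: Double Dess–Martin oxidation under bicarbonate buffer is neither basic nor nucleophilic, so both formyl groups are released in one operation without enolising C7 or deformylating the beta-keto aldehyde at C9.

Step 19
Reactants: 34 seco dialdehyde (4Z,6R,7S,10S)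
Product: 35 bicyclic 8,9-diol (4Z,6R,7R,8S,9R,10S)
Conditions: TiCl3(DME)1.5 (12 equiv), Zn–Cu couple (30 equiv), DME, reflux, 4 h; cool to rt; 34 in DME by syringe pump over 24 h (final about 2 mM); 10% aq K2CO3
Reagents that add atoms: none
Why: Each formyl group accepts one electron from the low-valent titanium and the two metal-bound ketyl carbons C8 and C9 combine, both oxygens staying on titanium until the basic work-up because deoxygenation to the alkene needs reflux temperature. The closest known reaction type is the McMurry-type intramolecular pinacol coupling of dialdehydes to medium and large 1,2-cycloalkanediols under high dilution. The ten-membered carbocycle closes by ketyl–ketyl combination with both C–O bonds exocyclic to the new ring, helped by the Z C4=C5 alkene, the flat furanone and the extended C5–C6–C7–C8 zigzag of the syn aldol array, which together fold C8 towards C9. C9 is controlled by C10: the tether can reach C9 only over the furanone face anti to the C14 methyl group, and O9 turns away from the ring oxygen towards the Lewis-basic C1 carbonyl oxygen that can share the titanium, which gives 9R. C8 is controlled by C7 in the Felkin–Anh sense, the new bond forming anti to the large alkenyl branch C11 (which thereby points out of the ring) and passing the C7 hydrogen, which gives 8S and is also the threo, ring-trans pairing generally preferred in titanium closures of rings of ten or more members. The step needs aldehyde-over-furanone chemoselectivity and an intact C7, secured because C1 is a vinylogous ester carbonyl that is much harder to reduce, no acrylate is present (the lactone is a bis-silyl ether), C9 has no alpha hydrogen, and 34 is made just before use and meets the reagent only at trace concentration.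

Step 20
Reactants: 35 bicyclic 8,9-diol (4Z,6R,7R,8S,9R,10S)
Product: 36 8-O-methacrylate with free 9-OH (4Z,6R,7R,8S,9R,10S)
Conditions: methacrylic anhydride (1.2 equiv), i-Pr2NEt, DMAP (0.1 equiv), CH2Cl2, −20 °C
Reagents that add atoms: methacrylic anhydride, C=C(C)C(=O)OC(=O)C(C)=C
Why: DMAP-catalysed acyl transfer picks the C8 hydroxyl because the C9 hydroxyl is neopentyl-like next to quaternary C10 and hydrogen-bonded to the C1 carbonyl, while the low temperature and weak base hold back acyl migration and retro-aldol cleavage of C9–C10.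

Step 21
Reactants: 36 8-O-methacrylate with free 9-OH
Product: 37 8-O-methacrylate 9-O-isovalerate (4Z,6R,7R,8S,9R,10S)
Conditions: isovaleric anhydride (3 equiv), DMAP (1 equiv), CH2Cl2, 0 °C to rt
Reagents that add atoms: isovaleric anhydride, CC(C)CC(=O)OC(=O)CC(C)C
Why: Forced DMAP-catalysed acylation of the one remaining, hindered hydroxyl with excess anhydride meets no competing site.

Step 22
Reactants: 37 8-O-methacrylate 9-O-isovalerate
Product: 38 C6,C12-diol with O15 still TBDPS-protected (4Z,6R,7S,8S,9R,10S)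
Conditions: 48% aq HF, MeCN, 0 °C
Reagents that add atoms: none
Why: Acidic fluoride desilylation sorts silyl ethers by acid stability, so both TBS ethers are cleaved while the far more acid-stable TBDPS ether and the two esters remain.

Step 23
Reactants: 38 C6,C12-diol
Product: 41 15-O-TBDPS ether of the target, via C12 enal 39 (not isolated), via lactol 40 (not isolated)
Conditions: TEMPO (0.2 equiv), PhI(OAc)2 (2.5 equiv), CH2Cl2, rt
Reagents that add atoms: none
Why: TEMPO/PhI(OAc)2 oxidative lactonisation, the oxoammonium salt oxidising the primary allylic C12 alcohol in preference to the secondary C6 alcohol, O6 closing the five-membered lactol 40 and a second oxidation giving the alpha-methylene-gamma-butyrolactone, trans-fused as fixed in step 8.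

Step 24
Reactants: 41 15-O-TBDPS ether of the target
Product: 42 target CNP0552093.1 (4Z,6R,7S,8S,9R,10S)
Conditions: HF·pyridine, pyridine, THF, 0 °C to rt (polypropylene vessel)
Reagents that add atoms: none
Why: Buffered acidic fluoride cleaves the last silyl ether and avoids basic fluoride, which could add to the methylene lactone or the methacrylate or trigger acyl migration.

Compound list
1 | 2-methylenepropane-1,3-diol | C=C(CO)CO | starting material
2 | 2-{[(tert-butyldimethylsilyl)oxy]methyl}prop-2-en-1-ol | C=C(CO)CO[Si](C)(C)C(C)(C)C | intermediate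
3 | 2-{[(tert-butyldimethylsilyl)oxy]methyl}allyl methanesulfonate (not isolated) | C=C(COS(C)(=O)=O)CO[Si](C)(C)C(C)(C)C | intermediate
4 | tert-butyl{[2-(chloromethyl)allyl]oxy}dimethylsilane | C=C(CCl)CO[Si](C)(C)C(C)(C)C | intermediate
5 | 2-{[(tert-butyldimethylsilyl)oxy]methyl}allylmagnesium chloride (not isolated) | C=C(C[Mg]Cl)CO[Si](C)(C)C(C)(C)C | intermediate
6 | 3-{[(tert-butyldimethylsilyl)oxy]methyl}but-3-enoic acid (C8, C7, C11, C13, C12) | C=C(CC(=O)O)CO[Si](C)(C)C(C)(C)C | intermediate
7 | (S)-4-benzyloxazolidin-2-one | O=C1N[C@@H](Cc2ccccc2)CO1 | starting material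
8 | mixed anhydride of 6 and pivalic acid (not isolated) | C=C(CC(=O)OC(=O)C(C)(C)C)CO[Si](C)(C)C(C)(C)C | intermediate
9 | lithium salt of 7 (not isolated) | [Li+].O=C1[N-][C@@H](Cc2ccccc2)CO1 | intermediate
10 | (S)-4-benzyl-3-(3-{[(tert-butyldimethylsilyl)oxy]methyl}but-3-enoyl)oxazolidin-2-one | C=C(CC(=O)N1C(=O)OC[C@@H]1Cc2ccccc2)CO[Si](C)(C)C(C)(C)C | intermediate
11 | but-2-yne-1,4-diol (C6, C5, C4, C15) | OCC#CCO | starting material
12 | 4-[(tert-butyldiphenylsilyl)oxy]but-2-yn-1-ol | OCC#CCO[Si](c1ccccc1)(c1ccccc1)C(C)(C)C | intermediate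
13 | sodium bis(2-methoxyethoxy) alkenylalanate, five-membered O–Al–C4 chelate (not isolated) | [Na+].COCCO[Al-]1(OCCOC)OCC=C1CO[Si](c2ccccc2)(c2ccccc2)C(C)(C)C | intermediate
14 | (Z)-4-[(tert-butyldiphenylsilyl)oxy]-3-iodobut-2-en-1-ol | OC/C=C(/CO[Si](c1ccccc1)(c1ccccc1)C(C)(C)C)I | intermediate
15 | (Z)-4-[(tert-butyldiphenylsilyl)oxy]-3-iodobut-2-enal | O=C/C=C(/CO[Si](c1ccccc1)(c1ccccc1)C(C)(C)C)I | intermediate
16 | (Z)-dibutylboron dienolate of 10 (not isolated) | CCCCB(CCCC)O/C(=C\C(=C)CO[Si](C)(C)C(C)(C)C)N1C(=O)OC[C@@H]1Cc2ccccc2 | intermediate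
17 | (S)-4-benzyl-3-{(2S,3S,4Z)-6-(TBDPS-oxy)-3-hydroxy-5-iodo-2-[3-(TBS-oxy)prop-1-en-2-yl]hex-4-enoyl}oxazolidin-2-one (6S,7S) | O=C1OC[C@H](Cc2ccccc2)N1C(=O)[C@@H](C(=C)CO[Si](C)(C)C(C)(C)C)[C@H](O)/C=C(/CO[Si](c3ccccc3)(c3ccccc3)C(C)(C)C)I | intermediate
18 | C6 TBS ether of 17 (4Z,6S,7S) | O=C1OC[C@H](Cc2ccccc2)N1C(=O)[C@@H](C(=C)CO[Si](C)(C)C(C)(C)C)[C@H](O[Si](C)(C)C(C)(C)C)/C=C(/CO[Si](c3ccccc3)(c3ccccc3)C(C)(C)C)I | intermediate
19 | (2R,3S,4Z)-3-(TBS-oxy)-6-(TBDPS-oxy)-5-iodo-2-[3-(TBS-oxy)prop-1-en-2-yl]hex-4-en-1-ol (6S,7R) | OC[C@@H](C(=C)CO[Si](C)(C)C(C)(C)C)[C@H](O[Si](C)(C)C(C)(C)C)/C=C(/CO[Si](c1ccccc1)(c1ccccc1)C(C)(C)C)I | intermediate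
20 | (S)-lactic acid (C14, C10, C9) | C[C@H](O)C(=O)O | starting material
21 | pivalaldehyde | CC(C)(C)C=O | starting material
22 | (2S,5S)-2-tert-butyl-5-methyl-1,3-dioxolan-4-one (cis) | C[C@@H]1O[C@H](C(C)(C)C)OC1=O | intermediate
23 | 3-(trimethylsilyl)prop-2-ynal (C1, C2, C3) | C[Si](C)(C)C#CC=O | starting material
24 | lithium enolate of 22 (not isolated) | [Li+].CC1=C([O-])O[C@@H](C(C)(C)C)O1 | intermediate
25 | (2S,5R)-2-tert-butyl-5-[1-hydroxy-3-(trimethylsilyl)prop-2-yn-1-yl]-5-methyl-1,3-dioxolan-4-one (carbinol epimers) | C[C@]1(C(O)C#C[Si](C)(C)C)O[C@H](C(C)(C)C)OC1=O | intermediate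
26 | (2S)-2-methyl-5-(trimethylsilyl)pent-4-yne-1,2,3-triol (C3 epimers, not isolated) | OC[C@](C)(O)C(O)C#C[Si](C)(C)C | intermediate
27 | (2S)-2-methylpent-4-yne-1,2,3-triol (C3 epimers) | OC[C@](C)(O)C(O)C#C | intermediate
28 | (2S)-2-methyl-1-[(triethylsilyl)oxy]pent-4-yne-2,3-diol (C3 epimers) | CC[Si](CC)(CC)OC[C@](C)(O)C(O)C#C | intermediate
29 | seco enyne triol (4E,6R,7R,10S; C1 epimers): OH at C1, C8, C10; O6 and O12 TBS; O15 TBDPS; O9 TES | OC[C@@H](C(=C)CO[Si](C)(C)C(C)(C)C)[C@H](O[Si](C)(C)C(C)(C)C)/C=C(/CO[Si](c1ccccc1)(c1ccccc1)C(C)(C)C)C#CC(O)[C@@](C)(O)CO[Si](CC)(CC)CC | intermediate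
30 | alpha'-hydroxy enynone (4E,6R,7R,10S): C1 ketone of 29 | OC[C@@H](C(=C)CO[Si](C)(C)C(C)(C)C)[C@H](O[Si](C)(C)C(C)(C)C)/C=C(/CO[Si](c1ccccc1)(c1ccccc1)C(C)(C)C)C#CC(=O)[C@@](C)(O)CO[Si](CC)(CC)CC | intermediate
31 | C3 diethylamino enaminone (C2=C3 geometry undefined, not isolated) | OC[C@@H](C(=C)CO[Si](C)(C)C(C)(C)C)[C@H](O[Si](C)(C)C(C)(C)C)/C=C(/CO[Si](c1ccccc1)(c1ccccc1)C(C)(C)C)C(=CC(=O)[C@@](C)(O)CO[Si](CC)(CC)CC)N(CC)CC | intermediate
32 | 9-O-TES furanone (4Z,6R,7R,10S, not isolated) | OC[C@@H](C(=C)CO[Si](C)(C)C(C)(C)C)[C@H](O[Si](C)(C)C(C)(C)C)/C=C(/CO[Si](c1ccccc1)(c1ccccc1)C(C)(C)C)C2=CC(=O)[C@@](C)(O2)CO[Si](CC)(CC)CC | intermediate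
33 | furanone 8,9-diol (4Z,6R,7R,10S): 2-(hydroxymethyl)-2-methyl-3(2H)-furanone bearing the C4–C8 chain at its 5-position | OC[C@@H](C(=C)CO[Si](C)(C)C(C)(C)C)[C@H](O[Si](C)(C)C(C)(C)C)/C=C(/CO[Si](c1ccccc1)(c1ccccc1)C(C)(C)C)C2=CC(=O)[C@@](C)(O2)CO | intermediate
34 | seco dialdehyde (4Z,6R,7S,10S), precursor of the key step | O=C[C@@H](C(=C)CO[Si](C)(C)C(C)(C)C)[C@H](O[Si](C)(C)C(C)(C)C)/C=C(/CO[Si](c1ccccc1)(c1ccccc1)C(C)(C)C)C2=CC(=O)[C@@](C)(O2)C=O | intermediate
35 | bicyclic 8,9-diol (4Z,6R,7R,8S,9R,10S), product of the key step | O[C@H]1[C@@H](C(=C)CO[Si](C)(C)C(C)(C)C)[C@H](O[Si](C)(C)C(C)(C)C)/C=C(/CO[Si](c3ccccc3)(c3ccccc3)C(C)(C)C)C2=CC(=O)[C@@](C)(O2)[C@@H]1O | intermediate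
36 | 8-O-methacrylate of 35, 9-OH free | C=C(C)C(=O)O[C@H]1[C@@H](C(=C)CO[Si](C)(C)C(C)(C)C)[C@H](O[Si](C)(C)C(C)(C)C)/C=C(/CO[Si](c3ccccc3)(c3ccccc3)C(C)(C)C)C2=CC(=O)[C@@](C)(O2)[C@@H]1O | intermediate
37 | 8-O-methacrylate 9-O-isovalerate of 35 | C=C(C)C(=O)O[C@H]1[C@@H](C(=C)CO[Si](C)(C)C(C)(C)C)[C@H](O[Si](C)(C)C(C)(C)C)/C=C(/CO[Si](c3ccccc3)(c3ccccc3)C(C)(C)C)C2=CC(=O)[C@@](C)(O2)[C@@H]1OC(=O)CC(C)C | intermediate
38 | C6,C12-diol (4Z,6R,7S,8S,9R,10S), O15 TBDPS | C=C(C)C(=O)O[C@H]1[C@@H](C(=C)CO)[C@H](O)/C=C(/CO[Si](c3ccccc3)(c3ccccc3)C(C)(C)C)C2=CC(=O)[C@@](C)(O2)[C@@H]1OC(=O)CC(C)C | intermediate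
39 | C12 enal with free 6-OH (not isolated) | C=C(C)C(=O)O[C@H]1[C@@H](C(=C)C=O)[C@H](O)/C=C(/CO[Si](c3ccccc3)(c3ccccc3)C(C)(C)C)C2=CC(=O)[C@@](C)(O2)[C@@H]1OC(=O)CC(C)C | intermediate
40 | C12 lactol, anomers (not isolated) | C=C(C)C(=O)O[C@H]1[C@H]2C(=C)C(O)O[C@@H]2/C=C(/CO[Si](c3ccccc3)(c3ccccc3)C(C)(C)C)C2=CC(=O)[C@@](C)(O2)[C@@H]1OC(=O)CC(C)C | intermediate
41 | 15-O-TBDPS ether of the target (4Z,6R,7S,8S,9R,10S) | C=C(C)C(=O)O[C@H]1[C@H]2C(=C)C(=O)O[C@@H]2/C=C(/CO[Si](c3ccccc3)(c3ccccc3)C(C)(C)C)C2=CC(=O)[C@@](C)(O2)[C@@H]1OC(=O)CC(C)C | intermediate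
42 | CNP0552093.1 (4Z,6R,7S,8S,9R,10S) | C=C(C)C(=O)O[C@H]1[C@H]2C(=C)C(=O)O[C@@H]2/C=C(/CO)C2=CC(=O)[C@@](C)(O2)[C@@H]1OC(=O)CC(C)C | target

Total step count: 24. Longest linear sequence: 17 steps (steps 1–4, 8–10, 15–24).

Steps most likely to fail

Step 19. Poor facial selectivity at C8 may occur, the two ketyls collapsing through the erythro pairing to the ring-cis diol. The fallback sets out from 34 and returns at 36.
- The coupling is run as described and the 8-epimeric (8R,9R) diol F1 is carried on.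
- SOCl2 and pyridine in CH2Cl2 at 0 °C give the cyclic sulfite F2.
- A brief oxidation with NaIO4 and catalytic RuCl3 in MeCN–H2O at 0 °C gives the cyclic sulfate F3.
- C9 sits next to quaternary C10 and is closed to SN2 attack. Caesium methacrylate in DMF therefore opens the sulfate only at C8, with inversion, to the caesium 9-sulfate of the 8S methacrylate F4.
- Catalytic H2SO4 with a little water in THF hydrolyses F4 to 36.
- C8 is then set by SN2 displacement instead of by the coupling, and the ester of step 20 is installed in the same move.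

Step 18. Configuration at C7 may be lost through enolisation, drift of the C11=C13 alkene into conjugation, or beta-elimination of the C6 silyloxy group. The danger arises while the slow oxidation of the neopentyl-like C9 carbinol is still running. The fallback sets out from 33 and returns at 34, and it stages the two oxidations by means of a temporary protecting group.
- TESCl and imidazole at −78 °C silylate the unhindered C8 hydroxyl to the 8-O-TES ether F5.
- Dess–Martin oxidation of the hindered C9 carbinol, now without time pressure, gives the robust non-enolisable 9-aldehyde F6.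
- AcOH–THF–H2O frees O8 to give the 8-hydroxy 9-aldehyde F7.
- A fast, base-free oxidation of this unhindered primary alcohol with catalytic TEMPO and PhI(OAc)2 delivers 34 directly before the coupling.

Step 20. Site selectivity may be poor and acyl migration from O8 to O9 may occur in the mono-ester. The fallback sets out from 35 and returns at 37, and it reverses the order of the esters with a temporary silyl group.
- TESOTf and 2,6-lutidine at −78 °C mark the more accessible hydroxyl as the 8-O-TES ether F8.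
- Excess isovaleric anhydride and DMAP then acylate O9 under forcing conditions to the 8-O-TES 9-isovalerate F9.
- PPTS in MeOH at 0 °C removes the TES group in the presence of the TBS and TBDPS ethers to give the 8-hydroxy 9-isovalerate F10.
- Methacrylic anhydride and DMAP put the sensitive methacrylate last onto the less hindered O8, giving 37.

Further compounds
F1 | step 19 | 8-epimeric (8R,9R) ring-cis diol | O[C@@H]1[C@@H](C(=C)CO[Si](C)(C)C(C)(C)C)[C@H](O[Si](C)(C)C(C)(C)C)/C=C(/CO[Si](c3ccccc3)(c3ccccc3)C(C)(C)C)C2=CC(=O)[C@@](C)(O2)[C@@H]1O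
F2 | step 19 | 8,9-cyclic sulfite of F1 (sulfur epimers) | O=S1O[C@@H]2[C@@H](C(=C)CO[Si](C)(C)C(C)(C)C)[C@H](O[Si](C)(C)C(C)(C)C)/C=C(/CO[Si](c4ccccc4)(c4ccccc4)C(C)(C)C)C3=CC(=O)[C@@](C)(O3)[C@@H]2O1
F3 | step 19 | 8,9-cyclic sulfate of F1 | O=S1(=O)O[C@@H]2[C@@H](C(=C)CO[Si](C)(C)C(C)(C)C)[C@H](O[Si](C)(C)C(C)(C)C)/C=C(/CO[Si](c4ccccc4)(c4ccccc4)C(C)(C)C)C3=CC(=O)[C@@](C)(O3)[C@@H]2O1
F4 | step 19 | caesium 9-sulfate of the 8S methacrylate | [Cs+].C=C(C)C(=O)O[C@H]1[C@@H](C(=C)CO[Si](C)(C)C(C)(C)C)[C@H](O[Si](C)(C)C(C)(C)C)/C=C(/CO[Si](c3ccccc3)(c3ccccc3)C(C)(C)C)C2=CC(=O)[C@@](C)(O2)[C@@H]1OS(=O)(=O)[O-]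
F5 | step 18 | 8-O-TES ether of 33 | CC[Si](CC)(CC)OC[C@@H](C(=C)CO[Si](C)(C)C(C)(C)C)[C@H](O[Si](C)(C)C(C)(C)C)/C=C(/CO[Si](c1ccccc1)(c1ccccc1)C(C)(C)C)C2=CC(=O)[C@@](C)(O2)CO
F6 | step 18 | 8-O-TES 9-aldehyde | CC[Si](CC)(CC)OC[C@@H](C(=C)CO[Si](C)(C)C(C)(C)C)[C@H](O[Si](C)(C)C(C)(C)C)/C=C(/CO[Si](c1ccccc1)(c1ccccc1)C(C)(C)C)C2=CC(=O)[C@@](C)(O2)C=O
F7 | step 18 | 8-hydroxy 9-aldehyde | OC[C@@H](C(=C)CO[Si](C)(C)C(C)(C)C)[C@H](O[Si](C)(C)C(C)(C)C)/C=C(/CO[Si](c1ccccc1)(c1ccccc1)C(C)(C)C)C2=CC(=O)[C@@](C)(O2)C=O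
F8 | step 20 | 8-O-TES ether of 35 | CC[Si](CC)(CC)O[C@H]1[C@@H](C(=C)CO[Si](C)(C)C(C)(C)C)[C@H](O[Si](C)(C)C(C)(C)C)/C=C(/CO[Si](c3ccccc3)(c3ccccc3)C(C)(C)C)C2=CC(=O)[C@@](C)(O2)[C@@H]1O
F9 | step 20 | 8-O-TES 9-isovalerate | CC[Si](CC)(CC)O[C@H]1[C@@H](C(=C)CO[Si](C)(C)C(C)(C)C)[C@H](O[Si](C)(C)C(C)(C)C)/C=C(/CO[Si](c3ccccc3)(c3ccccc3)C(C)(C)C)C2=CC(=O)[C@@](C)(O2)[C@@H]1OC(=O)CC(C)C
F10 | step 20 | 8-hydroxy 9-isovalerate | O[C@H]1[C@@H](C(=C)CO[Si](C)(C)C(C)(C)C)[C@H](O[Si](C)(C)C(C)(C)C)/C=C(/CO[Si](c3ccccc3)(c3ccccc3)C(C)(C)C)C2=CC(=O)[C@@](C)(O2)[C@@H]1OC(=O)CC(C)C
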